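The lower flavan unit is built by annulating its ring C onto the finished ring A: the aryl ether bond O1–C8a and the C4–C4a bond are made together. An aryllithium that already carries the complete upper unit (from the bromofluoro catechol ether 17) acylates the chiral 1,3-dioxan-4-one 5. The new C4 ketone, ortho to C8a–F, then activates displacement of fluoride by the C2 alkoxide released with acetone. The step exploits the ortho relation of carbinol carbon C4 and ether oxygen O1 on ring A. The same dioxanone, from an Evans glycolate aldol, also builds the upper unit; hydrogenolysis and a hydroxyl-directed ketone reduction finish the synthesis.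

Key step: step 12

Assumption: (S)-4-benzyl-3-[(benzyloxy)acetyl]oxazolidin-2-one (1) is taken as a purchasable reagent; if it is not in stock, it is one N-acylation of (S)-4-benzyloxazolidin-2-one with benzyloxyacetyl chloride away. Atom labels O1, C2, C3, C4, C4a and C8a are flavan (chromane) numbers, and the unit meant is named in words.

Step 1
Reactants: 1 (S)-4-benzyl-3-[(benzyloxy)acetyl]oxazolidin-2-one; 2 4-(benzyloxy)benzaldehyde
Product: 3 (4S)-4-benzyl-3-[(2S,3R)-2-(benzyloxy)-3-[4-(benzyloxy)phenyl]-3-hydroxypropanoyl]oxazolidin-2-one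
Conditions: Bu2BOTf, Et3N, CH2Cl2, −78 to 0 °C; then pH 7 buffer, MeOH, H2O2, 0 °C
Reagents that add atoms: none
Why: Evans boron-mediated syn-glycolate aldol, in which the Z-boron enolate reacts through a closed chair transition state on the face away from the auxiliary benzyl group and should set C2 (S, benzyloxy) and C3 (R, hydroxyl) as the syn pair.

Step 2
Reactants: 3 aldol adduct
Product: 4 (2S,3R)-2-(benzyloxy)-3-[4-(benzyloxy)phenyl]-3-hydroxypropanoic acid
Conditions: LiOH, H2O2, THF/H2O, 0 °C; then Na2SO3; HCl to pH 2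
Reagents that add atoms: hydrogen peroxide, OO (as LiOOH; it supplies the hydroxyl oxygen of the carboxyl group)
Why: Hydroperoxide cleavage of the auxiliary attacks the exocyclic imide carbonyl selectively under conditions too mild for retro-aldol cleavage or α-epimerisation.

Step 3
Reactants: 4 hydroxy acid
Product: 5 (5S,6R)-5-(benzyloxy)-6-[4-(benzyloxy)phenyl]-2,2-dimethyl-1,3-dioxan-4-one
Conditions: 2-methoxypropene, PPTS (cat.), CH2Cl2, 0 to 23 °C
Reagents that add atoms: 2-methoxypropene, COC(C)=C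
Why: Acid-catalysed acetalisation with an enol ether ties the β-hydroxyl and the carboxyl group into a six-membered acetal lactone, which masks the future O1 and turns the carboxyl carbon into an acyl donor without touching a stereocentre.

Step 4
Reactants: 6 3-fluoro-2-hydroxybenzaldehyde
Product: 7 2-(benzyloxy)-3-fluorobenzaldehyde
Conditions: BnBr, K2CO3, DMF, 23 °C
Reagents that add atoms: benzyl bromide, BrCc1ccccc1
Why: Williamson etherification of the acidic phenol.

Step 5
Reactants: 7 2-(benzyloxy)-3-fluorobenzaldehyde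
Product: 9 2-(benzyloxy)-3-fluorophenol, via aryl formate 8 (not isolated)
Conditions: mCPBA, CH2Cl2, 23 °C; then K2CO3 (cat.), MeOH, 0 °C
Reagents that add atoms: mCPBA, OOC(=O)c1cccc(Cl)c1
Why: Baeyer–Villiger oxidation in which the ortho-alkoxyaryl group migrates in preference to hydrogen, followed by methanolysis of the formate, places the free hydroxyl on the carbon that will become C7 of the lower unit.

Step 6
Reactants: 9 2-(benzyloxy)-3-fluorophenol
Product: 10 2-(benzyloxy)-4-bromo-3-fluorophenol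
Conditions: NBS, MeCN, 0 °C
Reagents that add atoms: N-bromosuccinimide, O=C1CCC(=O)N1Br
Why: Electrophilic aromatic bromination goes para to the free hydroxyl, which puts bromine next to fluorine and blocks the para position for step 10.

Step 7
Reactants: 10 2-(benzyloxy)-4-bromo-3-fluorophenol
Product: 11 1,2-bis(benzyloxy)-4-bromo-3-fluorobenzene
Conditions: BnBr, K2CO3, DMF, 23 °C
Reagents that add atoms: benzyl bromide, BrCc1ccccc1
Why: Williamson etherification.

Step 8
Reactants: 11 1,2-bis(benzyloxy)-4-bromo-3-fluorobenzene; 5 dioxanone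
Product: 14 (2R,3S)-3,7,8-tris(benzyloxy)-2-[4-(benzyloxy)phenyl]chroman-4-one, via aryllithium 12 (not isolated), via fluoro ketone alkoxide 13 (not isolated)
Conditions: n-BuLi, THF, −78 °C; add to 5, THF, −78 °C; then 23 °C; DMPU, 45 °C
Reagents that add atoms: none
Why: This is the cascade of step 12 on the simple arene (Br/Li exchange, acylation of the aryllithium by the lactone carbonyl with loss of acetone, then SNAr closure of the freed alkoxide onto the ketone-activated C–F bond), with C2 and C3 carried over unchanged from 5 as the 2,3-cis pair.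

Step 9
Reactants: 14 chromanone
Product: 15 (2R,3R,4R)-3,7,8-tris(benzyloxy)-2-[4-(benzyloxy)phenyl]chroman-4-ol
Conditions: NaBH4, THF/EtOH, 0 °C
Reagents that add atoms: none
Why: Borohydride reduction of the aryl ketone, where attack anti to the quasi-axial 3-benzyloxy group should give the all-cis 4-ol; the C4 configuration is erased in step 10.

Step 10
Reactants: 15 chroman-4-ol; 10 2-(benzyloxy)-4-bromo-3-fluorophenol
Product: 16 2-(benzyloxy)-4-bromo-3-fluoro-6-[(2R,3R,4S)-3,7,8-tris(benzyloxy)-2-[4-(benzyloxy)phenyl]chroman-4-yl]phenol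
Conditions: 10 (4 equiv), TMSOTf (0.2 equiv), CH2Cl2, −40 to −10 °C
Reagents that add atoms: none
Why: Friedel–Crafts alkylation through the flavan-4-yl cation (stabilised by O1 and the 7-benzyloxy group), in which the phenol reacts at its only free ortho position because bromine blocks the para position, and approach anti to the quasi-axial 3-benzyloxy group of the 2,3-cis cation should set the 3,4-trans (4β) aryl bond.

Step 11
Reactants: 16 coupled phenol
Product: 17 (2R,3R,4R)-3,7,8-tris(benzyloxy)-2-[4-(benzyloxy)phenyl]-4-[2,3-bis(benzyloxy)-5-bromo-4-fluorophenyl]chromane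
Conditions: BnBr, K2CO3, DMF, 50 °C
Reagents that add atoms: benzyl bromide, BrCc1ccccc1
Why: Williamson etherification removes the acidic proton before the lithiation and keeps the para oxygen from weakening the ketone activation in step 12 (same geometry as 16; the C4 descriptor changes only through priority).

Step 12
Reactants: 17 aryl bromide carrying the upper unit; 5 dioxanone
Product: 20 (2R,3S)-3,7,8-tris(benzyloxy)-2-[4-(benzyloxy)phenyl]-6-[(2R,3R,4R)-3,7,8-tris(benzyloxy)-2-[4-(benzyloxy)phenyl]chroman-4-yl]chroman-4-one, via aryllithium 18 (not isolated), via fluoro ketone alkoxide 19 (not isolated)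
Conditions: n-BuLi, THF, −78 °C; add to 5, THF, −78 °C; then 23 °C; DMPU, 45 °C
Reagents that add atoms: none
Why: Br/Li exchange gives aryllithium 18, which acylates at the lactone carbonyl of 5 (C4–C4a bond) with ring opening and loss of acetone to the β-lithiooxy 2-fluoroaryl ketone 19; its C4 carbonyl, ortho to C8a–F, then activates addition–elimination of fluoride by the C2 alkoxide (O1–C8a bond). The closest known reaction types are the acylation of organolithiums by lactones to hydroxy ketones and the SNAr closure of 3-hydroxy-1-(2-fluoroaryl)propan-1-ones to chroman-4-ones. Ring C closes as a six-membered ring by attack of O1 on the aromatic carbon C8a, formally 6-endo-trig on the vinylogous acceptor C4=O/C4a=C8a. No stereocentre is formed: C2 (R) and C3 (S) of the new ring come unchanged from 5, because none of their bonds is broken. The step needs single acylation (inverse addition at −78 °C, hindered α-alkoxy ketone), closure through O1 only (the 3-oxygen is benzylated, so no five-membered closure can compete) and no epimerisation at C3 (the cascade ends neutral, with lithium fluoride and acetone as the only by-products).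

Step 13
Reactants: 20 octabenzyl biflavanoid ketone
Product: 21 (2R,3S)-3,7,8-trihydroxy-2-(4-hydroxyphenyl)-6-[(2R,3R,4S)-3,7,8-trihydroxy-2-(4-hydroxyphenyl)chroman-4-yl]chroman-4-one
Conditions: H2 (1 atm), Pd(OH)2/C, THF/MeOH, 23 °C
Reagents that add atoms: none
Why: Catalytic hydrogenolysis removes all eight benzyl ethers while C4 of the lower unit is still a ketone, so that no benzylic C4–O bond is exposed to hydrogen.

Step 14
Reactants: 21 free phenolic ketone
Product: 22 (2R,3R,4S)-2-(4-hydroxyphenyl)-6-[(2R,3R,4S)-3,7,8-trihydroxy-2-(4-hydroxyphenyl)chroman-4-yl]chromane-3,4,7,8-tetrol (target)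
Conditions: Me4NBH(OAc)3, MeCN/AcOH, −20 °C
Reagents that add atoms: none
Why: Hydroxyl-directed reduction of the Evans–Saksena type, in which the quasi-axial 3-hydroxyl exchanges onto boron and delivers hydride to the same face of the C4 carbonyl, so that the new C4 hydroxyl should come out anti to the 3-hydroxyl (3,4-trans, 4S).

Compound list
1 | (S)-4-benzyl-3-[(benzyloxy)acetyl]oxazolidin-2-one | O=C(COCc1ccccc1)N1[C@@H](Cc2ccccc2)COC1=O | starting material
2 | 4-(benzyloxy)benzaldehyde | O=Cc1ccc(OCc2ccccc2)cc1 | starting material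
3 | (4S)-4-benzyl-3-[(2S,3R)-2-(benzyloxy)-3-[4-(benzyloxy)phenyl]-3-hydroxypropanoyl]oxazolidin-2-one | O[C@H](c1ccc(OCc2ccccc2)cc1)[C@H](OCc1ccccc1)C(=O)N1[C@@H](Cc2ccccc2)COC1=O | intermediate
4 | (2S,3R)-2-(benzyloxy)-3-[4-(benzyloxy)phenyl]-3-hydroxypropanoic acid | O[C@H](c1ccc(OCc2ccccc2)cc1)[C@H](OCc1ccccc1)C(=O)O | intermediate
5 | (5S,6R)-5-(benzyloxy)-6-[4-(benzyloxy)phenyl]-2,2-dimethyl-1,3-dioxan-4-one (cis) | CC1(C)O[C@H](c2ccc(OCc3ccccc3)cc2)[C@H](OCc2ccccc2)C(=O)O1 | intermediate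
6 | 3-fluoro-2-hydroxybenzaldehyde | O=Cc1cccc(F)c1O | starting material
7 | 2-(benzyloxy)-3-fluorobenzaldehyde | O=Cc1cccc(F)c1OCc1ccccc1 | intermediate
8 | 2-(benzyloxy)-3-fluorophenyl formate | O=COc1cccc(F)c1OCc1ccccc1 | intermediate
9 | 2-(benzyloxy)-3-fluorophenol | Oc1cccc(F)c1OCc1ccccc1 | intermediate
10 | 2-(benzyloxy)-4-bromo-3-fluorophenol | Oc1ccc(Br)c(F)c1OCc1ccccc1 | intermediate
11 | 1,2-bis(benzyloxy)-4-bromo-3-fluorobenzene | Brc1ccc(OCc2ccccc2)c(OCc2ccccc2)c1F | intermediate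
12 | [3,4-bis(benzyloxy)-2-fluorophenyl]lithium | [Li]c1ccc(OCc2ccccc2)c(OCc2ccccc2)c1F | intermediate
13 | lithium (1R,2S)-2-(benzyloxy)-1-[4-(benzyloxy)phenyl]-3-[3,4-bis(benzyloxy)-2-fluorophenyl]-3-oxopropan-1-olate | [Li]O[C@H](c1ccc(OCc2ccccc2)cc1)[C@H](OCc1ccccc1)C(=O)c1ccc(OCc2ccccc2)c(OCc2ccccc2)c1F | intermediate
14 | (2R,3S)-3,7,8-tris(benzyloxy)-2-[4-(benzyloxy)phenyl]chroman-4-one (2,3-cis) | O1[C@H](c2ccc(OCc3ccccc3)cc2)[C@H](OCc2ccccc2)C(=O)c2ccc(OCc3ccccc3)c(OCc3ccccc3)c21 | intermediate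
15 | (2R,3R,4R)-3,7,8-tris(benzyloxy)-2-[4-(benzyloxy)phenyl]chroman-4-ol (all-cis) | O1[C@H](c2ccc(OCc3ccccc3)cc2)[C@H](OCc2ccccc2)[C@H](O)c2ccc(OCc3ccccc3)c(OCc3ccccc3)c21 | intermediate
16 | 2-(benzyloxy)-4-bromo-3-fluoro-6-[(2R,3R,4S)-3,7,8-tris(benzyloxy)-2-[4-(benzyloxy)phenyl]chroman-4-yl]phenol (2,3-cis-3,4-trans) | c1ccc(cc1)COc1ccc([C@H]2Oc3c(ccc(OCc4ccccc4)c3OCc3ccccc3)[C@H](c3cc(Br)c(F)c(OCc4ccccc4)c3O)[C@H]2OCc2ccccc2)cc1 | intermediate
17 | (2R,3R,4R)-3,7,8-tris(benzyloxy)-2-[4-(benzyloxy)phenyl]-4-[2,3-bis(benzyloxy)-5-bromo-4-fluorophenyl]chromane (2,3-cis-3,4-trans) | c1ccc(cc1)COc1ccc([C@H]2Oc3c(ccc(OCc4ccccc4)c3OCc3ccccc3)[C@H](c3cc(Br)c(F)c(OCc4ccccc4)c3OCc3ccccc3)[C@H]2OCc2ccccc2)cc1 | intermediate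
18 | {3,4-bis(benzyloxy)-2-fluoro-5-[(2R,3R,4R)-3,7,8-tris(benzyloxy)-2-[4-(benzyloxy)phenyl]chroman-4-yl]phenyl}lithium | c1ccc(cc1)COc1ccc([C@H]2Oc3c(ccc(OCc4ccccc4)c3OCc3ccccc3)[C@H](c3cc([Li])c(F)c(OCc4ccccc4)c3OCc3ccccc3)[C@H]2OCc2ccccc2)cc1 | intermediate
19 | lithium (1R,2S)-2-(benzyloxy)-1-[4-(benzyloxy)phenyl]-3-{3,4-bis(benzyloxy)-2-fluoro-5-[(2R,3R,4R)-3,7,8-tris(benzyloxy)-2-[4-(benzyloxy)phenyl]chroman-4-yl]phenyl}-3-oxopropan-1-olate | c1ccc(cc1)COc1ccc([C@H]2Oc3c(ccc(OCc4ccccc4)c3OCc3ccccc3)[C@H](c3cc(C(=O)[C@@H](OCc4ccccc4)[C@H](O[Li])c4ccc(OCc5ccccc5)cc4)c(F)c(OCc4ccccc4)c3OCc3ccccc3)[C@H]2OCc2ccccc2)cc1 | intermediate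
20 | (2R,3S)-3,7,8-tris(benzyloxy)-2-[4-(benzyloxy)phenyl]-6-[(2R,3R,4R)-3,7,8-tris(benzyloxy)-2-[4-(benzyloxy)phenyl]chroman-4-yl]chroman-4-one | c1ccc(cc1)COc1ccc([C@H]2Oc3c(ccc(OCc4ccccc4)c3OCc3ccccc3)[C@H](c3cc4c(c(OCc5ccccc5)c3OCc3ccccc3)O[C@H](c3ccc(OCc5ccccc5)cc3)[C@H](OCc3ccccc3)C4=O)[C@H]2OCc2ccccc2)cc1 | intermediate
21 | (2R,3S)-3,7,8-trihydroxy-2-(4-hydroxyphenyl)-6-[(2R,3R,4S)-3,7,8-trihydroxy-2-(4-hydroxyphenyl)chroman-4-yl]chroman-4-one | Oc1ccc([C@H]2Oc3c(ccc(O)c3O)[C@H](c3cc4c(c(O)c3O)O[C@H](c3ccc(O)cc3)[C@H](O)C4=O)[C@H]2O)cc1 | intermediate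
22 | (2R,3R,4S)-2-(4-hydroxyphenyl)-6-[(2R,3R,4S)-3,7,8-trihydroxy-2-(4-hydroxyphenyl)chroman-4-yl]chromane-3,4,7,8-tetrol | Oc1ccc([C@H]2Oc3c(ccc(O)c3O)[C@H](c3cc4c(c(O)c3O)O[C@H](c3ccc(O)cc3)[C@H](O)[C@H]4O)[C@H]2O)cc1 | target

Total step count: 14. Longest linear sequence: 11 steps (steps 4 to 14, from 6).

Steps most likely to fail

Step 12. The aryllithium may enolise the dioxanone (with β-elimination) instead of acylating, may add twice to the nascent ketone, or the aldolate may undergo retro-aldol cleavage and C3 epimerisation before the ring closes; step 8 tests the same cascade on the simple arene beforehand. The fallback sets out from 17 (with an acyl donor made from 3) and comes back at 20, making the two bonds in separate operations from an acyl donor that cannot over-add. Aldol adduct 3 is opened with AlMe3 and MeNHOMe·HCl to the Weinreb amide (2S,3R)-2-(benzyloxy)-3-[4-(benzyloxy)phenyl]-3-hydroxy-N-methoxy-N-methylpropanamide F1. This is silylated (TBSOTf, 2,6-lutidine) to its tert-butyldimethylsilyl ether F2. The aryllithium from 17 (n-BuLi, THF, −78 °C) is acylated by F2 to the isolable silyloxy 2-fluoroaryl ketone F3. TBAF in THF at 0 °C then frees the C2 alkoxide, which closes ring C by SNAr and gives 20.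

Step 10. Ionised 15 may be captured by ring A of a second molecule of 15 (self-condensation) faster than by the halogenated, only moderately nucleophilic phenol, or may stop at O-alkylation. The fallback sets out from 15 and comes back at 16. A Mitsunobu etherification of 15 with 10 (PPh3, DIAD, THF, 0 °C) first fixes the partners as the aryl ether (2R,3S,4S)-3,7,8-tris(benzyloxy)-4-[2-(benzyloxy)-4-bromo-3-fluorophenoxy]-2-[4-(benzyloxy)phenyl]chromane F4. A catalytic Lewis acid (TMSOTf, CH2Cl2, −78 °C) then induces the 1,3-shift from oxygen to the ortho carbon within the ion pair, again anti to the 3-benzyloxy group, to give 16.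

Step 14. Facial selectivity may be insufficient if external hydride attack anti to the 3-hydroxyl competes with internal delivery, which would give the 3,4-cis epimer. The fallback sets out from 21 and comes back at 22. Reduction with NaBH4 (EtOH/H2O, 0 °C) is taken deliberately to the 3,4-cis diol, the C4 epimer of the target F5. This is then epimerised at C4 in dilute aqueous HCl at 23 to 50 °C through the benzylic cation, which water should capture anti to the 3-hydroxyl to give 22.

Further compounds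
F1 | step 12 | (2S,3R)-2-(benzyloxy)-3-[4-(benzyloxy)phenyl]-3-hydroxy-N-methoxy-N-methylpropanamide | O[C@H](c1ccc(OCc2ccccc2)cc1)[C@H](OCc1ccccc1)C(=O)N(C)OC
F2 | step 12 | (2S,3R)-2-(benzyloxy)-3-[4-(benzyloxy)phenyl]-3-[(tert-butyldimethylsilyl)oxy]-N-methoxy-N-methylpropanamide | CC(C)(C)[Si](C)(C)O[C@H](c1ccc(OCc2ccccc2)cc1)[C@H](OCc1ccccc1)C(=O)N(C)OC
F3 | step 12 | (2S,3R)-2-(benzyloxy)-3-[4-(benzyloxy)phenyl]-3-[(tert-butyldimethylsilyl)oxy]-1-{3,4-bis(benzyloxy)-2-fluoro-5-[(2R,3R,4R)-3,7,8-tris(benzyloxy)-2-[4-(benzyloxy)phenyl]chroman-4-yl]phenyl}propan-1-one | c1ccc(cc1)COc1ccc([C@H]2Oc3c(ccc(OCc4ccccc4)c3OCc3ccccc3)[C@H](c3cc(C(=O)[C@@H](OCc4ccccc4)[C@H](O[Si](C)(C)C(C)(C)C)c4ccc(OCc5ccccc5)cc4)c(F)c(OCc4ccccc4)c3OCc3ccccc3)[C@H]2OCc2ccccc2)cc1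
F4 | step 10 | (2R,3S,4S)-3,7,8-tris(benzyloxy)-4-[2-(benzyloxy)-4-bromo-3-fluorophenoxy]-2-[4-(benzyloxy)phenyl]chromane (2,3-cis-3,4-trans) | c1ccc(cc1)COc1ccc([C@H]2Oc3c(ccc(OCc4ccccc4)c3OCc3ccccc3)[C@H](Oc3ccc(Br)c(F)c3OCc3ccccc3)[C@H]2OCc2ccccc2)cc1
F5 | step 14 | (2R,3R,4R)-2-(4-hydroxyphenyl)-6-[(2R,3R,4S)-3,7,8-trihydroxy-2-(4-hydroxyphenyl)chroman-4-yl]chromane-3,4,7,8-tetrol (C4 epimer of the target in the lower unit) | Oc1ccc([C@H]2Oc3c(ccc(O)c3O)[C@H](c3cc4c(c(O)c3O)O[C@H](c3ccc(O)cc3)[C@H](O)[C@@H]4O)[C@H]2O)cc1
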